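The readings were generated by integration with made-up constants.

Begin with the easy step: each capture agent takes one open intermediate and stops. In both asked flasks its charge is smaller than the substrate's, so it is the limiting reagent of that step. Define the ceiling C, the charge of capture agent divided by the charge of substrate: 1.60% in zeta, 5.00% in alpha.

all flasks: substrate 0.50 M
- Thursday's: partner 0.55 M; capture agent 0.011 M; run made earlier
- Saturday's: partner 0.55 M; capture agent 0.032 M; run made earlier
- Friday's: partner 1.2 M; capture agent 0.025 M; run made earlier
- zeta: partner 1.50 M; capture agent 0.00800 M; time 2.0 h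
- alpha: partner 0.550 M; capture agent 0.0250 M; time 6.0 h

| run | time / h | target / % | trapped intermediate / % |
|---|---|---|---|
| Thursday's | 0.333 | 1 | 1 |
| Thursday's | 0.833 | 9 | 1 |
| Thursday's | 2.00 | 27 | 2 |
| Thursday's | 4.00 | 38 | 3 |
| Saturday's | 1.00 | 14 | 4 |
| Saturday's | 2.00 | 26 | 5 |
| Saturday's | 3.00 | 35 | 9 |
| Saturday's | 4.00 | 38 | 8 |
| Friday's | 1.00 | 19 | 4 |
| Friday's | 2.00 | 36 | 3 |
| Friday's | 3.00 | 45 | 6 |
| Friday's | 4.00 | 51 | 4 |

(readings scatter by 1.5 percentage points)

* the flask that ends with the higher share of target in all that became target or trapped intermediate, or "neither" when 2 percentage points or less lies between them (zeta / alpha / neither)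
* share of target in all that became target or trapped intermediate, zeta
* share of target in all that became target or trapped intermediate, alpha

Use the bench rule: trapped intermediate V equals C, and the share is S = P/(P + V), with P the target. Test it on the readings. Saturday's run has C = 6.40% and ends at 8%; Thursday's has 2.20% and ends at 3%. Both differ from C by about the scatter of 1.5 percentage points.

But this is the late end, and V starts from zero. Find the border from Saturday's reading at 1.00 h, which leaves a fraction L = 0.375 of the capture agent. Join the two ends with a rough exponential at Saturday's pace. This is an estimate and claims no constant pace, for open intermediate is not charged and grows from zero, and zeta holds more partner than Saturday's run: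

V = C × (1 − L^(t/t_r)), with t_r = 1.00 h

Zeta's ratio t/t_r is 2.00, which leaves 0.141 and gives V = 1.38%, close to the border. Alpha's ratio is 6.00, past the border, so V = C there.

Now borrow the target. Friday's 36% at 2.00 h gives zeta S = 96.3%. The last 38% of Saturday's run gives alpha 88.4%, and later target raises that figure. Hold my 96.3% for zeta and 88.4% for alpha against the margin of 2 points: I commit to zeta.

The forecast names zeta, with 96.5% for zeta and 90% for alpha, on the ground: “the agent is simply used up”.

The flasks give zeta: zeta 96.5%, alpha 89.4%. At 2.00 h zeta keeps 4.5% of its capture agent unbound, less than the 0.141 I borrowed. C less that part is 1.53%, and the trapped intermediate stands at 1.53%.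

    substrate → open intermediate (k = 3.29 × 10⁻⁴ s⁻¹)
    partner → second intermediate (k = 6.88 × 10⁻⁴ s⁻¹)
    open intermediate + second intermediate → target (k = 3.53 × 10⁻⁴ M⁻¹ s⁻¹)
    2 second intermediate → homo product (k = 3.67 × 10⁻⁴ M⁻¹ s⁻¹)
    open intermediate + capture agent → trapped intermediate (k = 0.00219 M⁻¹ s⁻¹)

Take the neighbour of zeta with 0.020 M of capture agent. Here C = 4.00%, and zeta's unbound part gives V = 3.82%, so with zeta's target S = 91.6%. The computed flask holds 3.81% trapped intermediate and a share of 91.5%.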